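**Retrosynthetic overview**
- The target, (3S)-dihydroisocoumarin with a (2S)-2-acetoxy-3-hydroxy-3-methylbutyl chain at C7, comes from the corresponding triol lactone by acetylation of its only secondary alcohol.
- The δ-lactone ring is closed last, by transesterification of an ortho-(2-hydroxypropyl)benzoate.
- The benzene ring is made by a [4+2] cycloaddition/aromatisation of a Brassard-type vinylketene silyl acetal (C5–C8 plus side chain) with an alkynoate (C1, C3, C4, C4a, C8a).
- The diene is built on a γ-butyrolactone from L-glutamic acid; this lactone carries the side-chain stereocentre and its C–O bond is cleaved on aromatisation, freeing the 8-OH and the side-chain 2-OH.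
- The alkynoate comes from ethyl propiolate and (S)-propylene oxide (C3 stereocentre). Ring order: bought γ-lactone (sacrificed), then benzene ring, then δ-lactone.

Assumption: methyl (2S)-5-oxotetrahydrofuran-2-carboxylate, the methyl ester of the lactone acid made from L-glutamic acid, is bought as such.

**Route**

Step 1
Reactants: 1 ethyl propiolate; 2 (S)-propylene oxide
Product: 4 ethyl (5S)-5-hydroxyhex-2-ynoate, via ethyl 3-lithiopropiolate 3 (not isolated)
Conditions: 1 (1.5 equiv), n-BuLi, THF, −78 °C; BF3·OEt2, then 2, −78 °C, 1 h; aq. NH4Cl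
Reagents that add atoms: none
Why: BF3-assisted SN2 opening of the epoxide at its CH2 terminus by the lithium acetylide (Yamaguchi–Hirao alkynylation) leaves the bought (S) carbinol carbon, the future C3, untouched.

Step 2
Reactants: 5 methyl (2S)-5-oxotetrahydrofuran-2-carboxylate
Product: 7 (5S)-5-(2-hydroxypropan-2-yl)dihydrofuran-2(3H)-one, via methyl ketone 6 (not isolated)
Conditions: MeMgBr (2.1 equiv), THF, −78 °C, 2 h; 1 M HCl, 0 °C
Reagents that add atoms: methylmagnesium bromide, C[Mg]Br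
Why: Double Grignard addition at −78 °C takes place only at the ester, which is activated by the α-acyloxy oxygen, while the γ-lactone survives and the (S) centre is retained because addition outruns enolisation.

Step 3
Reactants: 7 (5S)-5-(2-hydroxypropan-2-yl)dihydrofuran-2(3H)-one
Product: 9 (5S)-3-acetyl-5-(2-hydroxypropan-2-yl)dihydrofuran-2(3H)-one (C3 epimers), via dilithium alkoxide enolate 8 (not isolated)
Conditions: LiN(i-Pr)2 (LDA, 2.2 equiv), THF, −78 °C; MeC(O)N(OMe)Me (1.5 equiv), −78 → −20 °C; 1 M HCl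
Reagents that add atoms: N-methoxy-N-methylacetamide, CC(=O)N(C)OC
Why: The lactone enolate is C-acylated by the Weinreb amide in a crossed Claisen-type condensation whose chelated tetrahedral adduct stops over-reaction, the tertiary alkoxide being a spectator and the new C3 centre irrelevant because it becomes sp2 in the next step.

Step 4
Reactants: 9 (5S)-3-acetyl-5-(2-hydroxypropan-2-yl)dihydrofuran-2(3H)-one
Product: 11 (5S)-5-(2-hydroxypropan-2-yl)-3-(1-methoxyethylidene)dihydrofuran-2(3H)-one (E/Z mixture), via dimethyl ketal 10 (not isolated)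
Conditions: HC(OMe)3 (3 equiv), MeOH, p-TsOH·H2O (5 mol %), rt, 16 h; pyridine (10 mol %), concentrate, then PhMe, 100 °C, distil off MeOH
Reagents that add atoms: trimethyl orthoformate, COC(OC)OC
Why: Acid-catalysed ketalisation of the ketone by the orthoformate followed by loss of methanol gives the conjugated enol ether (a vinylogous carbonate) as the thermodynamic product, and its O-methyl group becomes the 6-OMe of the target.

Step 5
Reactants: 11 (5S)-5-(2-hydroxypropan-2-yl)-3-(1-methoxyethylidene)dihydrofuran-2(3H)-one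
Product: 13 (5S)-3-(1-methoxyvinyl)-2-(trimethylsilyloxy)-5-[2-(trimethylsilyloxy)propan-2-yl]-4,5-dihydrofuran, via dilithium alkoxide dienolate 12 (not isolated)
Conditions: LiN(i-Pr)2 (2.3 equiv), THF, −78 °C, 1 h; TMSCl (3 equiv), −78 °C → rt; concentrate, pentane, filter, use crude
Reagents that add atoms: chlorotrimethylsilane, C[Si](C)(C)Cl
Why: γ-Deprotonation of the vinylogous carbonate and O-silylation of the extended enolate (Brassard-type vinylketene acetal formation) give the 1,1,3-trioxygenated diene, the tertiary alkoxide being silylated in the same operation.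

Step 6
Reactants: 4 ethyl (5S)-5-hydroxyhex-2-ynoate; 13 (5S)-3-(1-methoxyvinyl)-2-(trimethylsilyloxy)-5-[2-(trimethylsilyloxy)propan-2-yl]-4,5-dihydrofuran
Product: 18 (3S)-7-[(2S)-2,3-dihydroxy-3-methylbutyl]-8-hydroxy-6-methoxy-3-methyl-3,4-dihydro-1H-isochromen-1-one, via silyl ether 14 (not isolated), via bicyclic Diels–Alder adduct 15 (not isolated), via aryl silyl ether 16 (not isolated), via hydroxy ester 17 (not isolated)
Conditions: 4, BSA (1.1 equiv), PhMe, rt, 1 h; 13 (1.4 equiv), 125 °C, sealed tube, 36 h; then Bu4NF (5 equiv), THF, 0 °C → rt; 1 M HCl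
Reagents that add atoms: none
Why: A regioselective Diels–Alder reaction joins the nucleophilic CH2 terminus of the vinylketene acetal to the β-carbon of the ynoate, the adduct aromatises by 1,4-elimination of the ring alkoxide (as Brassard adducts lose methanol) to unveil the 8-oxygen and the side-chain 2-hydroxyl, and fluoride then removes the silyl groups so that the (S)-alkoxide closes the δ-lactone by transesterification, both stereocentres being spectators.

Step 7
Reactants: 18 (3S)-7-[(2S)-2,3-dihydroxy-3-methylbutyl]-8-hydroxy-6-methoxy-3-methyl-3,4-dihydro-1H-isochromen-1-one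
Product: 20 (2S)-3-hydroxy-1-[(3S)-8-hydroxy-6-methoxy-3-methyl-1-oxo-3,4-dihydro-1H-isochromen-7-yl]-3-methylbutan-2-yl acetate, via diacetate 19 (not isolated)
Conditions: Ac2O (2.3 equiv), pyridine, DMAP (5 mol %), 0 °C → rt; then pyrrolidine (1.5 equiv), 0 °C, 20 min
Reagents that add atoms: acetic anhydride, CC(=O)OC(C)=O
Why: DMAP-catalysed acetylation esterifies the secondary alcohol and the phenol but not the hindered tertiary alcohol, and the much more electrophilic aryl acetate is then removed selectively by aminolysis with pyrrolidine, with no change at either stereocentre.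

**Compound list**

1 | ethyl propiolate | C#CC(=O)OCC | starting material
2 | (S)-propylene oxide | C[C@H]1CO1 | starting material
3 | ethyl 3-lithiopropiolate | [Li]C#CC(=O)OCC | intermediate
4 | ethyl (5S)-5-hydroxyhex-2-ynoate | CCOC(=O)C#CC[C@H](C)O | intermediate
5 | methyl (2S)-5-oxotetrahydrofuran-2-carboxylate | COC(=O)[C@@H]1CCC(=O)O1 | starting material
6 | (5S)-5-acetyldihydrofuran-2(3H)-one | CC(=O)[C@@H]1CCC(=O)O1 | intermediate
7 | (5S)-5-(2-hydroxypropan-2-yl)dihydrofuran-2(3H)-one | CC(C)(O)[C@@H]1CCC(=O)O1 | intermediate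
8 | dilithium alkoxide enolate of 7 | CC(C)(O[Li])[C@@H]1CC=C(O[Li])O1 | intermediate
9 | (5S)-3-acetyl-5-(2-hydroxypropan-2-yl)dihydrofuran-2(3H)-one (C3 epimers) | CC(=O)C1C[C@@H](C(C)(C)O)OC1=O | intermediate
10 | (5S)-3-(1,1-dimethoxyethyl)-5-(2-hydroxypropan-2-yl)dihydrofuran-2(3H)-one | COC(C)(OC)C1C[C@@H](C(C)(C)O)OC1=O | intermediate
11 | (5S)-5-(2-hydroxypropan-2-yl)-3-(1-methoxyethylidene)dihydrofuran-2(3H)-one (E/Z mixture) | COC(C)=C1C[C@@H](C(C)(C)O)OC1=O | intermediate
12 | dilithium alkoxide dienolate of 11 | C=C(OC)C1=C(O[Li])O[C@H](C(C)(C)O[Li])C1 | intermediate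
13 | (5S)-3-(1-methoxyvinyl)-2-(trimethylsilyloxy)-5-[2-(trimethylsilyloxy)propan-2-yl]-4,5-dihydrofuran | C=C(OC)C1=C(O[Si](C)(C)C)O[C@H](C(C)(C)O[Si](C)(C)C)C1 | intermediate
14 | ethyl (5S)-5-(trimethylsilyloxy)hex-2-ynoate | CCOC(=O)C#CC[C@H](C)O[Si](C)(C)C | intermediate
15 | ethyl (2S)-4-methoxy-7a-(trimethylsilyloxy)-2-[2-(trimethylsilyloxy)propan-2-yl]-6-[(2S)-2-(trimethylsilyloxy)propyl]-2,3,5,7a-tetrahydro-1-benzofuran-7-carboxylate (C7a epimers) | CCOC(=O)C1=C(C[C@H](C)O[Si](C)(C)C)CC(OC)=C2C[C@@H](C(C)(C)O[Si](C)(C)C)OC12O[Si](C)(C)C | intermediate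
16 | ethyl 3-[(2S)-2-hydroxy-3-methyl-3-(trimethylsilyloxy)butyl]-4-methoxy-2-(trimethylsilyloxy)-6-[(2S)-2-(trimethylsilyloxy)propyl]benzoate | CCOC(=O)c1c(C[C@H](C)O[Si](C)(C)C)cc(OC)c(C[C@H](O)C(C)(C)O[Si](C)(C)C)c1O[Si](C)(C)C | intermediate
17 | ethyl 3-[(2S)-2,3-dihydroxy-3-methylbutyl]-2-hydroxy-6-[(2S)-2-hydroxypropyl]-4-methoxybenzoate | CCOC(=O)c1c(C[C@H](C)O)cc(OC)c(C[C@H](O)C(C)(C)O)c1O | intermediate
18 | (3S)-7-[(2S)-2,3-dihydroxy-3-methylbutyl]-8-hydroxy-6-methoxy-3-methyl-3,4-dihydro-1H-isochromen-1-one | COc1cc2c(c(O)c1C[C@H](O)C(C)(C)O)C(=O)O[C@@H](C)C2 | intermediate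
19 | (2S)-1-[(3S)-8-acetoxy-6-methoxy-3-methyl-1-oxo-3,4-dihydro-1H-isochromen-7-yl]-3-hydroxy-3-methylbutan-2-yl acetate | COc1cc2c(c(OC(C)=O)c1C[C@H](OC(C)=O)C(C)(C)O)C(=O)O[C@@H](C)C2 | intermediate
20 | (2S)-3-hydroxy-1-[(3S)-8-hydroxy-6-methoxy-3-methyl-1-oxo-3,4-dihydro-1H-isochromen-7-yl]-3-methylbutan-2-yl acetate | COc1cc2c(c(O)c1C[C@H](OC(C)=O)C(C)(C)O)C(=O)O[C@@H](C)C2 | target

**Count and risks**

Total steps: 7. Longest linear sequence: 6 (steps 2, 3, 4, 5, 6, 7 from 5 to 20); step 1 is the one-step side branch.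

Step 6 is the most likely to fail. The β-alkyl ynoate is only a moderate dienophile, the 2-substituted ketene acetal 13 is thermally and hydrolytically fragile, and the adduct could aromatise by loss of silanol to a dihydrobenzofuran instead of ring-opening. The fallback sets out from 4 (and uses 13) and comes back at 18. Semi-hydrogenation of 4 (H2, Pd on CaCO3 poisoned with Pb(OAc)2, quinoline, EtOAc) gives ethyl (2Z,5S)-5-hydroxyhex-2-enoate F1. This lactonises (p-TsOH cat., PhH, rt) to (6S)-6-methyl-5,6-dihydro-2H-pyran-2-one F2. Br2 in CH2Cl2 gives (6S)-3,4-dibromo-6-methyltetrahydro-2H-pyran-2-one F3, and Et3N eliminates HBr to (6S)-3-bromo-6-methyl-5,6-dihydro-2H-pyran-2-one F4. F4 is a cis-locked α-bromo enoate, a more reactive dienophile that already holds the δ-lactone. Its Diels–Alder reaction with 13 (PhMe, 110 °C, then Et3N) is followed by loss of HBr and ring-opening aromatisation to (3S)-7-[(2S)-2-hydroxy-3-methyl-3-(trimethylsilyloxy)butyl]-6-methoxy-3-methyl-8-(trimethylsilyloxy)-3,4-dihydro-1H-isochromen-1-one F5. Bu4NF in THF then gives 18.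

Step 3 is the second risk. The lactone enolate may self-condense, or the tertiary alkoxide may interfere, before the Weinreb amide reacts. The fallback sets out from 7 and comes back at 9. The dianion 8 (LiN(i-Pr)2, 2.2 equiv, THF, −78 °C) is trapped with acetaldehyde in an aldol addition to give (5S)-3-(1-hydroxyethyl)-5-(2-hydroxypropan-2-yl)dihydrofuran-2(3H)-one F6 as a diastereomer mixture. Dess–Martin periodinane (CH2Cl2, NaHCO3, rt) oxidises only its secondary alcohol and gives 9.

Step 4 is the third risk. With a tetrasubstituted enol ether to form and a free tertiary alcohol under acid, ketal 10, a bridged mixed ketal or a dehydration product may result instead of 11. The fallback sets out from 9 and comes back at 18, avoiding the methyl enol ether altogether. TMSOTf (2.2 equiv) and Et3N in CH2Cl2 at 0 °C give (5S)-3-[1-(trimethylsilyloxy)ethylidene]-5-[2-(trimethylsilyloxy)propan-2-yl]dihydrofuran-2(3H)-one F7. LiN(i-Pr)2 and TMSCl in THF at −78 °C give the Chan-type diene (5S)-2-(trimethylsilyloxy)-3-[1-(trimethylsilyloxy)vinyl]-5-[2-(trimethylsilyloxy)propan-2-yl]-4,5-dihydrofuran F8. Cycloaddition with 14 (made from 4 with BSA as in step 6; PhMe, 125 °C), then Bu4NF and 1 M HCl, gives (3S)-7-[(2S)-2,3-dihydroxy-3-methylbutyl]-6,8-dihydroxy-3-methyl-3,4-dihydro-1H-isochromen-1-one F9. MeI (1.05 equiv) and K2CO3 in acetone at rt methylate only the non-chelated 6-OH and give 18.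

**Further compounds**

F1 | step 6 | ethyl (2Z,5S)-5-hydroxyhex-2-enoate | CCOC(=O)/C=C\C[C@H](C)O
F2 | step 6 | (6S)-6-methyl-5,6-dihydro-2H-pyran-2-one | C[C@H]1CC=CC(=O)O1
F3 | step 6 | (6S)-3,4-dibromo-6-methyltetrahydro-2H-pyran-2-one | C[C@H]1CC(Br)C(Br)C(=O)O1
F4 | step 6 | (6S)-3-bromo-6-methyl-5,6-dihydro-2H-pyran-2-one | C[C@H]1CC=C(Br)C(=O)O1
F5 | step 6 | (3S)-7-[(2S)-2-hydroxy-3-methyl-3-(trimethylsilyloxy)butyl]-6-methoxy-3-methyl-8-(trimethylsilyloxy)-3,4-dihydro-1H-isochromen-1-one | COc1cc2c(c(O[Si](C)(C)C)c1C[C@H](O)C(C)(C)O[Si](C)(C)C)C(=O)O[C@@H](C)C2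
F6 | step 3 | (5S)-3-(1-hydroxyethyl)-5-(2-hydroxypropan-2-yl)dihydrofuran-2(3H)-one | CC(O)C1C[C@@H](C(C)(C)O)OC1=O
F7 | step 4 | (5S)-3-[1-(trimethylsilyloxy)ethylidene]-5-[2-(trimethylsilyloxy)propan-2-yl]dihydrofuran-2(3H)-one | CC(O[Si](C)(C)C)=C1C[C@@H](C(C)(C)O[Si](C)(C)C)OC1=O
F8 | step 4 | (5S)-2-(trimethylsilyloxy)-3-[1-(trimethylsilyloxy)vinyl]-5-[2-(trimethylsilyloxy)propan-2-yl]-4,5-dihydrofuran | C=C(O[Si](C)(C)C)C1=C(O[Si](C)(C)C)O[C@H](C(C)(C)O[Si](C)(C)C)C1
F9 | step 4 | (3S)-7-[(2S)-2,3-dihydroxy-3-methylbutyl]-6,8-dihydroxy-3-methyl-3,4-dihydro-1H-isochromen-1-one | Oc1cc2c(c(O)c1C[C@H](O)C(C)(C)O)C(=O)O[C@@H](C)C2
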